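**Retrosynthetic overview**

1. Target 30 ⇐ (hydrogenolysis, desilylation) tertiary alcohol 28 ⇐ aryl Grignard 27 + spiro-epoxide 25 ⇐ 4-methylene-tetrahydrofuran 24 ⇐ diol 22 ⇐ α-methylene lactone 21.
2. Feature: the tetrahydrofuran ring (O1; C2 carrying the dihydrobenzofuran-5-yl group; C3 carrying CH2OH cis to it; C4, the carbinol with the guaiacylmethyl group; C5H2) is the cis-5-aryl-4-(silyloxymethyl)-3-methylene-γ-butyrolactone 21 in disguise. Its exocyclic CH2 becomes the benzylic carbon on C4 and its carbonyl carbon becomes C5.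
3. Key disconnection: 21 ⇒ aldehyde 18 + (E)-2-(methoxycarbonyl)allylboronate 5 (C2–C3 by chair allylboration, O1–C5 by lactonisation).
4. 18 ⇐ bromide 15 ⇐ cis-dihydrobenzofuran ester 13 by rhodium-carbenoid C–H insertion of diazo ester 12 (from 4-bromo-2-methoxyphenol 6); 5 ⇐ Morita–Baylis–Hillman acetate 4.
5. Ring order: dihydrobenzofuran (step 8), lactone (step 12), tetrahydrofuran (step 14), oxirane as a relay (made in step 15, opened in step 17).

Key step: step 12

Assumption: the sense of induction of Rh2(S-PTTL)4 (step 8) and of (R)-TRIP (step 12) is taken from the behaviour of the parent substrates; if either proves opposite, the antipodal catalyst is used and nothing else changes. Compounds 8 and 10 are taken as purchased (10 as its solution in Et2O).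

In names from compound 19 onwards, Ar* = (2R,3R)-2-[4-(benzyloxy)-3-methoxyphenyl]-3-{[(tert-butyldimethylsilyl)oxy]methyl}-7-methoxy-2,3-dihydro-1-benzofuran-5-yl.

**Route**

Step 1
Reactants: 1 (tert-butyldimethylsilyloxy)acetaldehyde; 2 methyl acrylate
Product: 3 methyl 4-[(tert-butyldimethylsilyl)oxy]-3-hydroxy-2-methylenebutanoate (racemic)
Conditions: DABCO (0.3 equiv), methyl acrylate (3 equiv, neat), rt
Reagents that add atoms: none
Why: Morita–Baylis–Hillman reaction, in which the ammonium enolate formed from DABCO and the acrylate adds to the unhindered, inductively activated α-silyloxy aldehyde; the carbinol centre is racemic and is erased in step 3.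

Step 2
Reactants: 3 Morita–Baylis–Hillman alcohol
Product: 4 methyl 3-acetoxy-4-[(tert-butyldimethylsilyl)oxy]-2-methylenebutanoate (racemic)
Conditions: Ac2O, Et3N, DMAP (5 mol %), CH2Cl2, 0 °C
Reagents that add atoms: acetic anhydride, CC(=O)OC(C)=O
Why: DMAP-catalysed acylation turns the secondary allylic hydroxyl into the leaving group for the allylic substitution; it is run cold and briefly so that the acetate does not transpose.

Step 3
Reactants: 4 allylic acetate
Product: 5 methyl (E)-4-[(tert-butyldimethylsilyl)oxy]-2-[(4,4,5,5-tetramethyl-1,3,2-dioxaborolan-2-yl)methyl]but-2-enoate (CH2B cis to CH2OTBS)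
Conditions: B2pin2 (1.1 equiv), CuCl (10 mol %), KOAc (1.2 equiv), DMF, rt
Reagents that add atoms: bis(pinacolato)diboron, CC1(C)OB(OC1(C)C)B1OC(C)(C)C(C)(C)O1
Why: Copper-catalysed allylic borylation (formal SN2′): the boryl copper species adds boron to the terminal acrylate carbon and the copper enolate expels acetate, which should place CH2OTBS trans to the ester as is usual for SN2′ products of Morita–Baylis–Hillman acetates; a minor (Z)-isomer would be removed by chromatography.

Step 4
Reactants: 6 4-bromo-2-methoxyphenol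
Product: 7 4-bromo-2-iodo-6-methoxyphenol
Conditions: iodine (1.05 equiv), NaHCO3, THF/H2O, 0 °C → rt
Reagents that add atoms: iodine, [I][I]
Why: Electrophilic aromatic iodination of the phenol/phenoxide: the para position is blocked by bromine and the hydroxyl outranks the methoxy group as director, so iodine should enter ortho to OH.

Step 5
Reactants: 7 4-bromo-2-iodo-6-methoxyphenol; 8 4-(benzyloxy)-3-methoxybenzyl alcohol
Product: 9 1-(benzyloxy)-4-[(4-bromo-2-iodo-6-methoxyphenoxy)methyl]-2-methoxybenzene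
Conditions: PPh3, DIAD, THF, 0 °C → rt
Reagents that add atoms: none
Why: Mitsunobu etherification: the acidic phenol is a good pronucleophile for the oxyphosphonium ion of the primary benzylic alcohol, and neither acid nor strong base touches the electron-rich benzyl unit.

Step 6
Reactants: 9 aryl iodide; 10 (2-tert-butoxy-2-oxoethyl)zinc bromide (Reformatsky reagent, 0.5 M in Et2O)
Product: 11 tert-butyl 2-{2-[(4-benzyloxy-3-methoxybenzyl)oxy]-5-bromo-3-methoxyphenyl}acetate
Conditions: Pd(PPh3)4 (5 mol %), 10 (1.5 equiv), THF/DMPU, 50 °C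
Reagents that add atoms: none
Why: Negishi-type arylation of a Reformatsky reagent: zerovalent palladium inserts into the C–I bond much faster than into the C–Br bond of this electron-rich ring, transmetalation and reductive elimination give the arylacetate, and the tert-butyl ester suppresses Claisen self-condensation.

Step 7
Reactants: 11 tert-butyl arylacetate
Product: 12 tert-butyl 2-{2-[(4-benzyloxy-3-methoxybenzyl)oxy]-5-bromo-3-methoxyphenyl}-2-diazoacetate
Conditions: 4-acetamidobenzenesulfonyl azide (p-ABSA), DBU, MeCN, 0 °C → rt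
Reagents that add atoms: 4-acetamidobenzenesulfonyl azide, CC(=O)Nc1ccc(cc1)S(=O)(=O)N=[N+]=[N-]
Why: Regitz diazo transfer: DBU deprotonates the benzylic ester α-carbon and the enolate takes the diazo group from the sulfonyl azide, the standard entry to aryl diazoacetates.

Step 8
Reactants: 12 aryl diazoacetate
Product: 13 tert-butyl (2R,3S)-2-[4-(benzyloxy)-3-methoxyphenyl]-5-bromo-7-methoxy-2,3-dihydro-1-benzofuran-3-carboxylate (2-aryl and 3-ester cis)
Conditions: Rh2(S-PTTL)4 [dirhodium tetrakis(N-phthaloyl-(S)-tert-leucinate)] (1 mol %), toluene, −60 °C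
Reagents that add atoms: none
Why: Intramolecular 1,5 C–H insertion of a donor/acceptor rhodium carbenoid into the ether-activated benzylic C–H bond, a reaction known for 2-(benzyloxy)phenyl diazoacetates to give cis-2-aryl-2,3-dihydrobenzofuran-3-carboxylates; the compact hydride-transfer-like transition state sets C2 and C3 cis and the chiral carboxylate ligands select the enantiomer.

Step 9
Reactants: 13 cis ester
Product: 14 {(2R,3R)-2-[4-(benzyloxy)-3-methoxyphenyl]-5-bromo-7-methoxy-2,3-dihydro-1-benzofuran-3-yl}methanol (cis)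
Conditions: LiAlH4, THF, −20 → 0 °C
Reagents that add atoms: none
Why: Hydride reduction of the ester at low temperature should outrun enolisation, so the base-labile cis C3 centre is kept, and the aryl bromide and benzyl ether are inert to LiAlH4 at this temperature.

Step 10
Reactants: 14 primary alcohol
Product: 15 (2R,3R)-2-[4-(benzyloxy)-3-methoxyphenyl]-5-bromo-3-{[(tert-butyldimethylsilyl)oxy]methyl}-7-methoxy-2,3-dihydro-1-benzofuran
Conditions: TBSCl, imidazole, DMF, rt
Reagents that add atoms: tert-butyldimethylsilyl chloride, CC(C)(C)[Si](C)(C)Cl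
Why: Standard imidazole-mediated silylation of an unhindered primary alcohol, giving an ether stable to organolithium, hydride, peracid and Grignard reagents used later.

Step 11
Reactants: 15 aryl bromide
Product: 18 (2R,3R)-2-[4-(benzyloxy)-3-methoxyphenyl]-3-{[(tert-butyldimethylsilyl)oxy]methyl}-7-methoxy-2,3-dihydro-1-benzofuran-5-carbaldehyde (cis), via aryllithium 16 (not isolated), via lithium hemiaminal alkoxide 17 (not isolated)
Conditions: n-BuLi (1.1 equiv), THF, −78 °C; DMF (3 equiv), −78 → 0 °C; aq. NH4Cl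
Reagents that add atoms: N,N-dimethylformamide, CN(C)C=O
Why: Bromine–lithium exchange at −78 °C is faster than any deprotonation, and the aryllithium is formylated by DMF (Bouveault-type formylation), the tetrahedral adduct releasing the aldehyde only on work-up.

Step 12
Reactants: 18 aldehyde; 5 (E)-allylboronate
Product: 21 (4R,5R)-5-Ar*-4-{[(tert-butyldimethylsilyl)oxy]methyl}-3-methylenedihydrofuran-2(3H)-one (aryl and CH2OTBS cis), via O-boryl homoallylic ester 19 (not isolated), via syn hydroxy ester 20 (not isolated)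
Conditions: 5 (1.5 equiv), (R)-TRIP [(R)-3,3′-bis(2,4,6-triisopropylphenyl)-1,1′-binaphthyl-2,2′-diyl hydrogen phosphate] (10 mol %), 4 Å MS, toluene, 0 °C → rt; aq. NaHCO3; then PPTS (10 mol %), CH2Cl2, rt
Reagents that add atoms: none
Why: Proposed new method: the phosphoric acid hydrogen-bonds to a pinacol oxygen of 5 and so raises the Lewis acidity of boron while aldehyde 18 binds boron, and the aldehyde carbon then bonds to the γ-carbon of the allyl unit through a closed six-membered chair to give borate 19; the closest known reactions are chiral phosphoric acid-catalysed allyl- and crotylboration of aryl aldehydes with pinacol boronates and the acid-catalysed addition of 2-alkoxycarbonyl allylboronates to aldehydes that gives α-methylene-γ-butyrolactones, and the new element is their combination on an ester-deactivated boronate. The γ-CH2OTBS group, cis to CH2B in (E)-5, has to sit axial in the chair with the aldehyde aryl group equatorial, so the syn relationship of the two new stereocentres (later C2 and C3 of the tetrahydrofuran) follows from the alkene geometry of the reagent. The absolute configuration (Re-face attack, R at the carbinol carbon) is set by the chiral acid, because the stereocentres already present in 18 lie five bonds from the carbonyl and cannot bias it. After hydrolysis of the O–B bond the syn hydroxy ester 20 closes the lactone by 5-exo-trig attack of the hydroxyl on the ester carbonyl with loss of methanol, and in the ring syn becomes aryl and CH2OTBS cis. The step also needs chemoselectivity: the benzylic C–O bonds flanked by para-alkoxyaryl groups (the new lactone C5–O and the dihydrobenzofuran C2–O) ionise and epimerise under strong acid, which is why only a weak acid in toluene and pyridinium p-toluenesulfonate are used.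

Step 13
Reactants: 21 α-methylene lactone
Product: 22 (3R,4R)-4-Ar*-3-{[(tert-butyldimethylsilyl)oxy]methyl}-2-methylenebutane-1,4-diol
Conditions: i-Bu2AlH (4 equiv), CH2Cl2, −78 → 0 °C; aq. potassium sodium tartrate
Reagents that add atoms: none
Why: 1,2-Reduction of the α-methylene lactone by i-Bu2AlH through the lactol to the 2-methylene-1,4-diol, which leaves the benzylic C–O bond intact; this reductive opening is chosen over Lewis-acid/silane deoxygenation of a lactol because the two cis benzylic ethers with para-alkoxyaryl groups would be expected to ionise under BF3.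

Step 14
Reactants: 22 diol
Product: 24 (2R,3R)-2-Ar*-3-{[(tert-butyldimethylsilyl)oxy]methyl}-4-methylenetetrahydrofuran (cis), via primary allylic tosylate 23 (not isolated)
Conditions: TsCl (1.1 equiv), Et3N, DMAP (5 mol %), CH2Cl2, 0 °C; then t-BuOK (1.3 equiv), THF, 0 °C
Reagents that add atoms: none
Why: Selective sulfonylation of the primary allylic hydroxyl followed by intramolecular Williamson etherification (5-exo-tet) by the benzylic alkoxide; the benzylic C–O bond is never broken, so C2 keeps its configuration, and the tosylate is in place before the alkoxide is generated, which leaves little time for 1,3-silyl migration.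

Step 15
Reactants: 24 4-methylene-tetrahydrofuran
Product: 25 (3R,6R,7R)-6-Ar*-7-{[(tert-butyldimethylsilyl)oxy]methyl}-1,5-dioxaspiro[2.4]heptane (oxirane oxygen trans to CH2OTBS)
Conditions: mCPBA (1.3 equiv), NaHCO3, CH2Cl2, 0 °C
Reagents that add atoms: 3-chloroperbenzoic acid, O=C(OO)c1cccc(Cl)c1
Why: Prilezhaev epoxidation of the 1,1-disubstituted exocyclic alkene; the C3 silyloxymethyl and the C2 aryl group are cis and shield the same face, so the peracid should approach from the other face and place the oxirane oxygen trans to CH2OTBS, as the C4 hydroxyl of the target requires.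

Step 16
Reactants: 6 4-bromo-2-methoxyphenol
Product: 26 1-(benzyloxy)-4-bromo-2-methoxybenzene
Conditions: BnBr, K2CO3, acetone, reflux
Reagents that add atoms: benzyl bromide, BrCc1ccccc1
Why: Williamson etherification of the phenoxide with a reactive benzylic halide, giving the protected precursor of the guaiacyl nucleophile.

Step 17
Reactants: 25 spiro-epoxide; 26 1-(benzyloxy)-4-bromo-2-methoxybenzene
Product: 28 (3S,4R,5R)-3-[4-(benzyloxy)-3-methoxybenzyl]-5-Ar*-4-{[(tert-butyldimethylsilyl)oxy]methyl}tetrahydrofuran-3-ol, via arylmagnesium bromide 27 (not isolated)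
Conditions: 26, Mg turnings, THF, 50 °C; then 25, CuBr·SMe2 (10 mol %), THF, −30 → 0 °C; aq. NH4Cl
Reagents that add atoms: none
Why: Copper-catalysed SN2 opening of the 2,2-disubstituted epoxide by the aryl Grignard reagent at the unhindered CH2 terminus makes the benzylic C–C bond without touching the quaternary carbinol carbon, so the C4 configuration set in step 15 is carried over.

Step 18
Reactants: 28 bis-silyl ether
Product: 29 (3S,4R,5R)-3-[4-(benzyloxy)-3-methoxybenzyl]-5-{(2R,3R)-2-[4-(benzyloxy)-3-methoxyphenyl]-3-(hydroxymethyl)-7-methoxy-2,3-dihydro-1-benzofuran-5-yl}-4-(hydroxymethyl)tetrahydrofuran-3-ol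
Conditions: Bu4NF (3 equiv), THF, rt
Reagents that add atoms: none
Why: Fluoride-mediated cleavage of both primary silyl ethers under non-acidic conditions, which the acid-labile cis benzylic ethers tolerate.

Step 19
Reactants: 29 bis-benzyl ether
Product: 30 (3S,4R,5R)-3-(4-hydroxy-3-methoxybenzyl)-5-[(2R,3R)-2-(4-hydroxy-3-methoxyphenyl)-3-(hydroxymethyl)-7-methoxy-2,3-dihydro-1-benzofuran-5-yl]-4-(hydroxymethyl)tetrahydrofuran-3-ol (CNP0284796.1)
Conditions: H2 (1 atm), Pd/C (10 wt % Pd), EtOAc/MeOH, rt
Reagents that add atoms: none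
Why: Hydrogenolysis of the two primary aryl benzyl ethers, which should be cleaved much faster than the cyclic secondary benzylic ethers under neutral conditions at 1 atm; the reaction is stopped when 29 is consumed.

**Compound list**

1 | (tert-butyldimethylsilyloxy)acetaldehyde | O=CCO[Si](C)(C)C(C)(C)C | starting material
2 | methyl acrylate | C=CC(=O)OC | starting material
3 | methyl 4-[(tert-butyldimethylsilyl)oxy]-3-hydroxy-2-methylenebutanoate (racemic) | C=C(C(=O)OC)C(O)CO[Si](C)(C)C(C)(C)C | intermediate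
4 | methyl 3-acetoxy-4-[(tert-butyldimethylsilyl)oxy]-2-methylenebutanoate (racemic) | C=C(C(=O)OC)C(OC(C)=O)CO[Si](C)(C)C(C)(C)C | intermediate
5 | methyl (E)-4-[(tert-butyldimethylsilyl)oxy]-2-[(pinacolboryl)methyl]but-2-enoate | COC(=O)/C(CB1OC(C)(C)C(C)(C)O1)=C/CO[Si](C)(C)C(C)(C)C | intermediate
6 | 4-bromo-2-methoxyphenol | COc1cc(Br)ccc1O | starting material
7 | 4-bromo-2-iodo-6-methoxyphenol | COc1cc(Br)cc(I)c1O | intermediate
8 | 4-(benzyloxy)-3-methoxybenzyl alcohol | OCc1ccc(OCc2ccccc2)c(OC)c1 | starting material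
9 | 1-(benzyloxy)-4-[(4-bromo-2-iodo-6-methoxyphenoxy)methyl]-2-methoxybenzene | COc1cc(Br)cc(I)c1OCc1ccc(OCc2ccccc2)c(OC)c1 | intermediate
10 | (2-tert-butoxy-2-oxoethyl)zinc bromide | CC(C)(C)OC(=O)C[Zn]Br | starting material
11 | tert-butyl 2-{2-[(4-benzyloxy-3-methoxybenzyl)oxy]-5-bromo-3-methoxyphenyl}acetate | COc1cc(Br)cc(CC(=O)OC(C)(C)C)c1OCc1ccc(OCc2ccccc2)c(OC)c1 | intermediate
12 | tert-butyl 2-{2-[(4-benzyloxy-3-methoxybenzyl)oxy]-5-bromo-3-methoxyphenyl}-2-diazoacetate | COc1cc(Br)cc(C(=[N+]=[N-])C(=O)OC(C)(C)C)c1OCc1ccc(OCc2ccccc2)c(OC)c1 | intermediate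
13 | tert-butyl (2R,3S)-2-[4-(benzyloxy)-3-methoxyphenyl]-5-bromo-7-methoxy-2,3-dihydro-1-benzofuran-3-carboxylate (cis) | Brc1cc(OC)c2c(c1)[C@H](C(=O)OC(C)(C)C)[C@H](c1ccc(OCc3ccccc3)c(OC)c1)O2 | intermediate
14 | {(2R,3R)-2-[4-(benzyloxy)-3-methoxyphenyl]-5-bromo-7-methoxy-2,3-dihydro-1-benzofuran-3-yl}methanol (cis) | Brc1cc(OC)c2c(c1)[C@H](CO)[C@H](c1ccc(OCc3ccccc3)c(OC)c1)O2 | intermediate
15 | (2R,3R)-2-[4-(benzyloxy)-3-methoxyphenyl]-5-bromo-3-{[(tert-butyldimethylsilyl)oxy]methyl}-7-methoxy-2,3-dihydro-1-benzofuran | Brc1cc(OC)c2c(c1)[C@H](CO[Si](C)(C)C(C)(C)C)[C@H](c1ccc(OCc3ccccc3)c(OC)c1)O2 | intermediate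
16 | 5-lithio analogue of 15 (aryllithium) | [Li]c1cc(OC)c2c(c1)[C@H](CO[Si](C)(C)C(C)(C)C)[C@H](c1ccc(OCc3ccccc3)c(OC)c1)O2 | intermediate
17 | lithium (dimethylamino)(aryl)methoxide from 16 and DMF (carbinol centre undefined) | [Li]OC(N(C)C)c1cc(OC)c2c(c1)[C@H](CO[Si](C)(C)C(C)(C)C)[C@H](c1ccc(OCc3ccccc3)c(OC)c1)O2 | intermediate
18 | (2R,3R)-2-[4-(benzyloxy)-3-methoxyphenyl]-3-{[(tert-butyldimethylsilyl)oxy]methyl}-7-methoxy-2,3-dihydro-1-benzofuran-5-carbaldehyde (cis) | O=Cc1cc(OC)c2c(c1)[C@H](CO[Si](C)(C)C(C)(C)C)[C@H](c1ccc(OCc3ccccc3)c(OC)c1)O2 | intermediate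
19 | methyl (3R,4R)-4-Ar*-3-{[(tert-butyldimethylsilyl)oxy]methyl}-2-methylene-4-[(pinacolboryl)oxy]butanoate (syn) | C=C(C(=O)OC)[C@H](CO[Si](C)(C)C(C)(C)C)[C@H](c1cc(OC)c2c(c1)[C@H](CO[Si](C)(C)C(C)(C)C)[C@H](c1ccc(OCc3ccccc3)c(OC)c1)O2)OB1OC(C)(C)C(C)(C)O1 | intermediate
20 | methyl (3R,4R)-4-Ar*-3-{[(tert-butyldimethylsilyl)oxy]methyl}-4-hydroxy-2-methylenebutanoate (syn) | C=C(C(=O)OC)[C@H](CO[Si](C)(C)C(C)(C)C)[C@H](c1cc(OC)c2c(c1)[C@H](CO[Si](C)(C)C(C)(C)C)[C@H](c1ccc(OCc3ccccc3)c(OC)c1)O2)O | intermediate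
21 | (4R,5R)-5-Ar*-4-{[(tert-butyldimethylsilyl)oxy]methyl}-3-methylenedihydrofuran-2(3H)-one (cis) | C=C1C(=O)O[C@@H](c2cc(OC)c3c(c2)[C@H](CO[Si](C)(C)C(C)(C)C)[C@H](c2ccc(OCc4ccccc4)c(OC)c2)O3)[C@H]1CO[Si](C)(C)C(C)(C)C | intermediate
22 | (3R,4R)-4-Ar*-3-{[(tert-butyldimethylsilyl)oxy]methyl}-2-methylenebutane-1,4-diol | C=C(CO)[C@H](CO[Si](C)(C)C(C)(C)C)[C@H](c1cc(OC)c2c(c1)[C@H](CO[Si](C)(C)C(C)(C)C)[C@H](c1ccc(OCc3ccccc3)c(OC)c1)O2)O | intermediate
23 | 1-O-(p-toluenesulfonyl) derivative of 22 | C=C(COS(=O)(=O)c1ccc(C)cc1)[C@H](CO[Si](C)(C)C(C)(C)C)[C@H](c1cc(OC)c2c(c1)[C@H](CO[Si](C)(C)C(C)(C)C)[C@H](c1ccc(OCc3ccccc3)c(OC)c1)O2)O | intermediate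
24 | (2R,3R)-2-Ar*-3-{[(tert-butyldimethylsilyl)oxy]methyl}-4-methylenetetrahydrofuran (cis) | C=C1CO[C@@H](c2cc(OC)c3c(c2)[C@H](CO[Si](C)(C)C(C)(C)C)[C@H](c2ccc(OCc4ccccc4)c(OC)c2)O3)[C@H]1CO[Si](C)(C)C(C)(C)C | intermediate
25 | (3R,6R,7R)-6-Ar*-7-{[(tert-butyldimethylsilyl)oxy]methyl}-1,5-dioxaspiro[2.4]heptane (oxirane O trans to CH2OTBS) | C1[C@@]2(O1)CO[C@@H](c3cc(OC)c4c(c3)[C@H](CO[Si](C)(C)C(C)(C)C)[C@H](c3ccc(OCc5ccccc5)c(OC)c3)O4)[C@H]2CO[Si](C)(C)C(C)(C)C | intermediate
26 | 1-(benzyloxy)-4-bromo-2-methoxybenzene | COc1cc(Br)ccc1OCc1ccccc1 | intermediate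
27 | [4-(benzyloxy)-3-methoxyphenyl]magnesium bromide | COc1cc([Mg]Br)ccc1OCc1ccccc1 | intermediate
28 | (3S,4R,5R)-3-[4-(benzyloxy)-3-methoxybenzyl]-5-Ar*-4-{[(tert-butyldimethylsilyl)oxy]methyl}tetrahydrofuran-3-ol | COc1cc(C[C@@]2(O)CO[C@@H](c3cc(OC)c4c(c3)[C@H](CO[Si](C)(C)C(C)(C)C)[C@H](c3ccc(OCc5ccccc5)c(OC)c3)O4)[C@H]2CO[Si](C)(C)C(C)(C)C)ccc1OCc1ccccc1 | intermediate
29 | (3S,4R,5R)-3-[4-(benzyloxy)-3-methoxybenzyl]-5-{(2R,3R)-2-[4-(benzyloxy)-3-methoxyphenyl]-3-(hydroxymethyl)-7-methoxy-2,3-dihydro-1-benzofuran-5-yl}-4-(hydroxymethyl)tetrahydrofuran-3-ol | COc1cc(C[C@@]2(O)CO[C@@H](c3cc(OC)c4c(c3)[C@H](CO)[C@H](c3ccc(OCc5ccccc5)c(OC)c3)O4)[C@H]2CO)ccc1OCc1ccccc1 | intermediate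
30 | (3S,4R,5R)-3-(4-hydroxy-3-methoxybenzyl)-5-[(2R,3R)-2-(4-hydroxy-3-methoxyphenyl)-3-(hydroxymethyl)-7-methoxy-2,3-dihydro-1-benzofuran-5-yl]-4-(hydroxymethyl)tetrahydrofuran-3-ol | COc1cc(C[C@@]2(O)CO[C@@H](c3cc(OC)c4c(c3)[C@H](CO)[C@H](c3ccc(O)c(OC)c3)O4)[C@H]2CO)ccc1O | target

**Step count**

Total: 19 steps. Longest linear sequence: 15 steps (6 → 30 through steps 4–15 and 17–19).

**Steps most likely to fail**

Step 12 (the step with the new-method label). The weak chiral acid may fail to turn over the ester-deactivated boronate, enantiofacial discrimination may be poor, or acid may ionise the benzylic lactone C–O bond and erode the cis relationship. The fallback uses known chemistry and sets out from aldehyde 18 and boronate 5. The addition is run without any acid in toluene at 80–100 °C; the uncatalysed addition of 2-alkoxycarbonyl allylboronates is stereospecific through the same closed chair, and borate 19 lactonises in the heat with loss of the boron methoxide. Only cis lactones should then form, namely 21 and its (4S,5S)-diastereomer F1. Because the dihydrobenzofuran is already a single enantiomer, the two are diastereomers and are separated by chromatography, and 21 comes back to the route at step 13. Catalyst control is thus replaced by separation.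

Step 15. Peracid delivery to the exocyclic alkene may be poorly face-selective, or the spiro-epoxide may be opened by 3-chlorobenzoic acid. The fallback sets out from 24. Dihydroxylation with OsO4 (catalytic) and N-methylmorpholine N-oxide, a bulkier reagent that should attack the open face more selectively, gives the diol F2 with the tertiary hydroxyl trans to CH2OTBS. Selective tosylation of its primary hydroxyl (TsCl, pyridine) gives the monotosylate F3, and K2CO3 in MeOH closes the oxirane by 3-exo-tet displacement. This gives 25, where the route is rejoined.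

Step 6. Oxidative addition may not discriminate cleanly between C–I and C–Br, or reductive elimination may be slow enough for the zinc enolate to be lost to self-condensation and protonation. The fallback sets out from iodide 9. Iodine–magnesium exchange with i-PrMgCl·LiCl at −40 °C, which is selective for the iodide, gives the arylmagnesium chloride F4. Acylation with di-tert-butyl oxalate at −78 °C gives the aryl glyoxylate F5, and condensation with p-toluenesulfonyl hydrazide gives the tosylhydrazone F6. DBU then effects Bamford–Stevens elimination to the diazo ester 12, where the route is rejoined; compound 11 and step 7 are bypassed.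

**Further compounds**

F1 | step 12 | (4S,5S)-5-Ar*-4-{[(tert-butyldimethylsilyl)oxy]methyl}-3-methylenedihydrofuran-2(3H)-one (cis lactone, diastereomer of 21) | C=C1C(=O)O[C@H](c2cc(OC)c3c(c2)[C@H](CO[Si](C)(C)C(C)(C)C)[C@H](c2ccc(OCc4ccccc4)c(OC)c2)O3)[C@@H]1CO[Si](C)(C)C(C)(C)C
F2 | step 15 | 5-Ar*-4-{[(tert-butyldimethylsilyl)oxy]methyl}-3-(hydroxymethyl)tetrahydrofuran-3-ol (tertiary OH trans to CH2OTBS) | OC[C@@]1(O)CO[C@@H](c2cc(OC)c3c(c2)[C@H](CO[Si](C)(C)C(C)(C)C)[C@H](c2ccc(OCc4ccccc4)c(OC)c2)O3)[C@H]1CO[Si](C)(C)C(C)(C)C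
F3 | step 15 | primary p-toluenesulfonate of F2 | Cc1ccc(cc1)S(=O)(=O)OC[C@@]1(O)CO[C@@H](c2cc(OC)c3c(c2)[C@H](CO[Si](C)(C)C(C)(C)C)[C@H](c2ccc(OCc4ccccc4)c(OC)c2)O3)[C@H]1CO[Si](C)(C)C(C)(C)C
F4 | step 6 | {2-[(4-benzyloxy-3-methoxybenzyl)oxy]-5-bromo-3-methoxyphenyl}magnesium chloride | COc1cc(Br)cc([Mg]Cl)c1OCc1ccc(OCc2ccccc2)c(OC)c1
F5 | step 6 | tert-butyl 2-{2-[(4-benzyloxy-3-methoxybenzyl)oxy]-5-bromo-3-methoxyphenyl}-2-oxoacetate | COc1cc(Br)cc(C(=O)C(=O)OC(C)(C)C)c1OCc1ccc(OCc2ccccc2)c(OC)c1
F6 | step 6 | p-toluenesulfonylhydrazone of F5 | COc1cc(Br)cc(C(=NNS(=O)(=O)c2ccc(C)cc2)C(=O)OC(C)(C)C)c1OCc1ccc(OCc2ccccc2)c(OC)c1
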